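**Retrosynthetic overview**
1. Kazinol K 17 ⇐ guaiacol-type diarylpropane 14: oxidative demethylation to the ring-B ortho-quinone, proton shift to a vinyl ortho-quinone methide, oxa-6π closure. The pyran ring is the only ring formed and it is formed last, from a C-prenyl group.
2. 14 ⇐ aryl prenyl ether 13 by aromatic Claisen rearrangement (ring-A 1,1-dimethylallyl group).
3. 13 ⇐ dihydrochalcone 9 ⇐ chalcone 8 ⇐ ketone 7 + aldehyde 4 (Claisen–Schmidt, C=C hydrogenation, C=O deoxygenation).
4. 4 ⇐ 5,6-dibromovanillin 2 (twofold Stille prenylation) ⇐ 5-bromovanillin 1; 7 ⇐ 2,4-dihydroxyacetophenone 5 + prenyl bromide 6.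
5. Both benzene rings are bought; no protecting groups; the vanillin methyl group is carried to the end and leaves as methanol in the key step.

Assumption: the target SMILES has no stereocentre and no stereogenic double bond, so kazinol K is achiral and there is no enantiomer to select.

Ring A is the resorcinol ring. Ring B is the ring that carries the two C-prenyl groups; its positions are primed, with C1' bearing the propane chain.

**Step 1**
Reactants: 1 5-bromovanillin (3-bromo-4-hydroxy-5-methoxybenzaldehyde)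
Product: 2 2,3-dibromo-4-hydroxy-5-methoxybenzaldehyde (5,6-dibromovanillin)
Conditions: Br2 (1.2 equiv), Fe powder (5 mol %), AcOH, 25 °C
Reagents that add atoms: bromine, BrBr
Why: Electrophilic aromatic bromination; with C5 already brominated, the free position para to the methoxy group (C6) is the most activated one, which is the established way to 5,6-dibromovanillin.

**Step 2**
Reactants: 2 2,3-dibromo-4-hydroxy-5-methoxybenzaldehyde; 3 tributyl(3-methylbut-2-en-1-yl)stannane
Product: 4 4-hydroxy-5-methoxy-2,3-bis(3-methylbut-2-en-1-yl)benzaldehyde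
Conditions: 3 (3 equiv), Pd(PPh3)4 (10 mol %), DMF, 100–110 °C, Ar; aq KF work-up
Reagents that add atoms: tributyl(3-methylbut-2-en-1-yl)stannane (3), CCCC[Sn](CCCC)(CCCC)CC=C(C)C
Why: Twofold Stille cross-coupling under neutral conditions tolerates the free phenol and the aldehyde; the C–Br bond ortho to the aldehyde reacts first, and reductive elimination at the unsubstituted terminus of the prenyl-palladium intermediate gives the linear prenyl groups.

**Step 3**
Reactants: 5 2,4-dihydroxyacetophenone; 6 1-bromo-3-methylbut-2-ene (prenyl bromide)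
Product: 7 1-[2-hydroxy-4-(3-methylbut-2-en-1-yloxy)phenyl]ethanone
Conditions: 6 (1.1 equiv), K2CO3 (1.2 equiv), acetone, reflux
Reagents that add atoms: 1-bromo-3-methylbut-2-ene (6), CC(C)=CCBr
Why: Williamson ether synthesis; the 2-OH is tied up in a hydrogen bond to the ketone, so only the 4-OH is alkylated.

**Step 4**
Reactants: 4 4-hydroxy-5-methoxy-2,3-bis(3-methylbut-2-en-1-yl)benzaldehyde; 7 1-[2-hydroxy-4-(3-methylbut-2-en-1-yloxy)phenyl]ethanone
Product: 8 (E)-1-[2-hydroxy-4-(3-methylbut-2-en-1-yloxy)phenyl]-3-[4-hydroxy-5-methoxy-2,3-bis(3-methylbut-2-en-1-yl)phenyl]prop-2-en-1-one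
Conditions: KOH (50 % aq, excess), EtOH, 25→50 °C, N2, 48 h; then cold dilute HCl
Reagents that add atoms: none
Why: Claisen–Schmidt (crossed aldol) condensation of a methyl ketone with a non-enolizable aldehyde; dehydration under thermodynamic control gives the E-enone, and unprotected vanillin-type aldehydes are known to condense under strongly basic conditions, though slowly.

**Step 5**
Reactants: 8 the chalcone from step 4
Product: 9 1-[2-hydroxy-4-(3-methylbut-2-en-1-yloxy)phenyl]-3-[4-hydroxy-5-methoxy-2,3-bis(3-methylbut-2-en-1-yl)phenyl]propan-1-one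
Conditions: H2 (1 atm), RhCl(PPh3)3 (5 mol %), benzene/EtOH 1:1, 25 °C
Reagents that add atoms: none
Why: Homogeneous hydrogenation with Wilkinson's catalyst reduces the disubstituted enone C=C far faster than the trisubstituted prenyl alkenes and leaves the aryl ketone and the allylic ether alone.

**Step 6**
Reactants: 9 the dihydrochalcone from step 5
Product: 13 1-[2-hydroxy-4-(3-methylbut-2-en-1-yloxy)phenyl]-3-[4-hydroxy-5-methoxy-2,3-bis(3-methylbut-2-en-1-yl)phenyl]propane, via bis(ethyl carbonate) 10 (not isolated), via ortho-quinone methide 11 (not isolated), via ring-B ethyl carbonate 12 (not isolated)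
Conditions: ClCO2Et (2.5 equiv), Et3N (3 equiv), THF, 0 °C; NaBH4 (6 equiv), H2O/THF, 0→25 °C; then 2 M NaOH, MeOH, 25 °C; NH4Cl work-up
Reagents that add atoms: ethyl chloroformate, CCOC(=O)Cl (its atoms are present in 10, 11 and 12 and are all lost again before 13)
Why: Reductive deoxygenation of an ortho-hydroxyaryl ketone through its ethyl carbonate: hydride gives the benzylic alkoxide, the carbonate migrates to it and is expelled to give ortho-quinone methide 11, a second hydride adds 1,4 to give 12, and NaOH removes the remaining ring-B carbonate.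

**Step 7**
Reactants: 13 the diarylpropane prenyl ether from step 6
Product: 14 1-[2,4-dihydroxy-5-(2-methylbut-3-en-2-yl)phenyl]-3-[4-hydroxy-5-methoxy-2,3-bis(3-methylbut-2-en-1-yl)phenyl]propane
Conditions: PhNEt2, 195 °C, sealed tube, Ar, 1.5–2 h
Reagents that add atoms: none
Why: Aromatic Claisen rearrangement ([3,3]-sigmatropic) transfers the prenyl group with allylic inversion to the ortho carbon, which gives the 1,1-dimethylallyl group; C5 is preferred over C3, which sits between two oxygens and would have to take a quaternary carbon, and rearomatization makes the step irreversible.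

**Step 8**
Reactants: 14 the guaiacol-type diarylpropane from step 7
Product: 17 kazinol K, via ring-B ortho-quinone 15 (not isolated), via vinyl ortho-quinone methide 16 (not isolated)
Conditions: NaIO4 (1.05 equiv), THF/H2O 3:1, 0 °C, 10 min; extract into toluene; pyridine (2 equiv), toluene, 25→45 °C, Ar
Reagents that add atoms: water, O (source of the new oxygen at C5', the 8-OH of the chromene)
Why: Proposed new method: periodate attacks the most electron-rich phenol, the ortho-methoxy phenol of ring B, and gives ortho-quinone 15 with loss of methanol while the harder-to-oxidize resorcinol ring is left; pyridine then moves a proton from the C3' prenyl CH2 to give the (Z)-vinyl ortho-quinone methide 16, which closes irreversibly by oxa-6π electrocyclization to the 2H-chromene and leaves the C5' hydroxyl free; the closest known reactions are the Adler–Becker periodate oxidation of 2-methoxyphenols to ortho-quinones and the pyridine-induced isomerization of prenyl-benzoquinones to chromenols; no stereocentre is formed.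

**Compound list**
1 | 5-bromovanillin (3-bromo-4-hydroxy-5-methoxybenzaldehyde) | O=Cc1cc(Br)c(O)c(OC)c1 | starting material
2 | 2,3-dibromo-4-hydroxy-5-methoxybenzaldehyde (5,6-dibromovanillin) | O=Cc1c(Br)c(Br)c(O)c(OC)c1 | intermediate
3 | tributyl(3-methylbut-2-en-1-yl)stannane | CCCC[Sn](CCCC)(CCCC)CC=C(C)C | starting material
4 | 4-hydroxy-5-methoxy-2,3-bis(3-methylbut-2-en-1-yl)benzaldehyde | O=Cc1c(CC=C(C)C)c(CC=C(C)C)c(O)c(OC)c1 | intermediate
5 | 2,4-dihydroxyacetophenone | CC(=O)c1ccc(O)cc1O | starting material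
6 | 1-bromo-3-methylbut-2-ene (prenyl bromide) | CC(C)=CCBr | starting material
7 | 1-[2-hydroxy-4-(3-methylbut-2-en-1-yloxy)phenyl]ethanone | CC(=O)c1ccc(OCC=C(C)C)cc1O | intermediate
8 | (E)-1-[2-hydroxy-4-(3-methylbut-2-en-1-yloxy)phenyl]-3-[4-hydroxy-5-methoxy-2,3-bis(3-methylbut-2-en-1-yl)phenyl]prop-2-en-1-one | O=C(/C=C/c1cc(OC)c(O)c(CC=C(C)C)c1CC=C(C)C)c1ccc(OCC=C(C)C)cc1O | intermediate
9 | 1-[2-hydroxy-4-(3-methylbut-2-en-1-yloxy)phenyl]-3-[4-hydroxy-5-methoxy-2,3-bis(3-methylbut-2-en-1-yl)phenyl]propan-1-one | O=C(CCc1cc(OC)c(O)c(CC=C(C)C)c1CC=C(C)C)c1ccc(OCC=C(C)C)cc1O | intermediate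
10 | bis(ethyl carbonate) of 9 (both phenols acylated) | CCOC(=O)Oc1cc(OCC=C(C)C)ccc1C(=O)CCc1cc(OC)c(OC(=O)OCC)c(CC=C(C)C)c1CC=C(C)C | intermediate (not isolated)
11 | (E)-ortho-quinone methide of ring A: 6-alkylidene-3-(prenyloxy)cyclohexa-2,4-dien-1-one carrying the ring-B ethyl carbonate | O=C1C=C(OCC=C(C)C)C=C/C1=C\CCc1cc(OC)c(OC(=O)OCC)c(CC=C(C)C)c1CC=C(C)C | intermediate (not isolated)
12 | ring-B ethyl carbonate of 13 | Oc1cc(OCC=C(C)C)ccc1CCCc1cc(OC)c(OC(=O)OCC)c(CC=C(C)C)c1CC=C(C)C | intermediate (not isolated)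
13 | 1-[2-hydroxy-4-(3-methylbut-2-en-1-yloxy)phenyl]-3-[4-hydroxy-5-methoxy-2,3-bis(3-methylbut-2-en-1-yl)phenyl]propane | Oc1cc(OCC=C(C)C)ccc1CCCc1cc(OC)c(O)c(CC=C(C)C)c1CC=C(C)C | intermediate
14 | 1-[2,4-dihydroxy-5-(2-methylbut-3-en-2-yl)phenyl]-3-[4-hydroxy-5-methoxy-2,3-bis(3-methylbut-2-en-1-yl)phenyl]propane | C=CC(C)(C)c1cc(CCCc2cc(OC)c(O)c(CC=C(C)C)c2CC=C(C)C)c(O)cc1O | intermediate
15 | 5-{3-[2,4-dihydroxy-5-(2-methylbut-3-en-2-yl)phenyl]propyl}-3,4-bis(3-methylbut-2-en-1-yl)cyclohexa-3,5-diene-1,2-dione (ring-B ortho-quinone) | C=CC(C)(C)c1cc(CCCC2=CC(=O)C(=O)C(CC=C(C)C)=C2CC=C(C)C)c(O)cc1O | intermediate (not isolated)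
16 | (Z)-vinyl ortho-quinone methide of ring B (C4' carbonyl, C3' exocyclic 3-methylbut-2-enylidene, C5' hydroxyl) | C=CC(C)(C)c1cc(CCCC2=C(CC=C(C)C)/C(=C/C=C(C)C)C(=O)C(O)=C2)c(O)cc1O | intermediate (not isolated)
17 | kazinol K: 4-{3-[8-hydroxy-2,2-dimethyl-5-(3-methylbut-2-en-1-yl)-2H-chromen-6-yl]propyl}-6-(2-methylbut-3-en-2-yl)benzene-1,3-diol | C=CC(C)(C)c1cc(CCCc2cc(O)c3c(c2CC=C(C)C)C=CC(C)(C)O3)c(O)cc1O | target

**Step count:** 8 steps in total. Longest linear sequence: 7 steps (1 → 2 → 4 → 8 → 9 → 13 → 14 → 17); step 3 is a one-step side branch.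

**Steps most likely to fail, with fallbacks**

Step 8 (most likely). The ortho-quinone 15 can also tautomerize to para-quinone methides at the propane chain or at the C2' prenyl group. The chain-derived one could be trapped by the ring-A 2-OH as a flavan. Periodate may also attack the resorcinol ring. The fallback avoids the ortho-quinone altogether. It sets out from 14: DDQ (1.05 equiv) in benzene at 25 °C abstracts hydride from the benzylic-allylic CH2 of the C3' prenyl group next to the free phenol, and oxa-6π closure gives kazinol K 8-O-methyl ether F1. The methyl group is then removed by nucleophilic demethylation with NaSEt in DMF at 130 °C, which spares the three alkenes, and the route comes back at 17.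

Step 2. The second C–Br bond (flanked by the new prenyl group and the phenol, on an electron-rich ring) may couple slowly, and some branched (1,1-dimethylallyl) product may form. The fallback sets out from 2: twofold Suzuki–Miyaura allylation with allylboronic acid pinacol ester (Pd(OAc)2, SPhos, K3PO4, THF/H2O, 60 °C) gives 2,3-diallyl-4-hydroxy-5-methoxybenzaldehyde F2, where no regiochemical question arises. Cross-metathesis of both allyl groups with 2-methyl-2-butene (second-generation Grubbs catalyst RuCl2(=CHPh)(PCy3)(H2IMes), CH2Cl2, 40 °C) turns them into prenyl groups, and the route comes back at 4.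

Step 4. In base the aldehyde 4 is a para-formyl phenoxide with an ortho prenyl group, so it is a poor electrophile and the condensation may stall. The fallback sets out from 4: MOMCl and i-Pr2NEt in CH2Cl2 give 5-methoxy-4-(methoxymethoxy)-2,3-bis(3-methylbut-2-en-1-yl)benzaldehyde F3. This condenses normally with 7 (KOH, EtOH, 25 °C) to the MOM-protected chalcone F4. Mild acid (1 M HCl in MeOH/THF, 25 °C) removes the acetal, and the route comes back at 8.

**Further compounds**
F1 | step 8 | kazinol K 8-O-methyl ether: 4-{3-[8-methoxy-2,2-dimethyl-5-(3-methylbut-2-en-1-yl)-2H-chromen-6-yl]propyl}-6-(2-methylbut-3-en-2-yl)benzene-1,3-diol | C=CC(C)(C)c1cc(CCCc2cc(OC)c3c(c2CC=C(C)C)C=CC(C)(C)O3)c(O)cc1O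
F2 | step 2 | 2,3-diallyl-4-hydroxy-5-methoxybenzaldehyde | O=Cc1c(CC=C)c(CC=C)c(O)c(OC)c1
F3 | step 4 | 5-methoxy-4-(methoxymethoxy)-2,3-bis(3-methylbut-2-en-1-yl)benzaldehyde | O=Cc1c(CC=C(C)C)c(CC=C(C)C)c(OCOC)c(OC)c1
F4 | step 4 | (E)-1-[2-hydroxy-4-(3-methylbut-2-en-1-yloxy)phenyl]-3-[5-methoxy-4-(methoxymethoxy)-2,3-bis(3-methylbut-2-en-1-yl)phenyl]prop-2-en-1-one | O=C(/C=C/c1cc(OC)c(OCOC)c(CC=C(C)C)c1CC=C(C)C)c1ccc(OCC=C(C)C)cc1O
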